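(The earlier runs and the new flask stem from a simulated flask with constants of no real substance; the scatter is artificial.)

The pitfall in alpha is to take the first fall of substrate as the flask's time constant: up to 0.833 h it gives a lifetime of 0.570 h, but the curve slows as reagent is spent.

| flask | substrate | reagent | remark | time |
|---|---|---|---|---|
| alpha | 0.21 M | 0.252 M | run made earlier |  |
| eta | 0.21 M | 0.13 M | run made earlier |  |
| zeta | 0.21 M | 0.50 M | run made earlier |  |
| maple | 0.21 M | 0.252 M | a closed flask charged with all of it at once and left for 10 h | 10 h |
| ash | 0.21 M | 0.252 M (fed, over 8.00 h) | all but reagent at the start; reagent goes in evenly over 8.00 h, the run ends at 10 h | 10 h |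
| oak | 0.21 M (fed, over 8.00 h) | 0.252 M | a stirred flask in which substrate is dosed at a steady rate over 8.00 h without added volume, worked up at 10 h | 10 h |
| larch | 0.21 M | 0.252 M | a single well-mixed tank run continuously and read at steady state, 10 h in it on average |  |

| run | time / h | target / % | substrate / % |
|---|---|---|---|
| alpha | 0.833 | 77.3 | 23.2 |
| alpha | 2.00 | 89.8 | 9.8 |
| alpha | 4.00 | 95.8 | 4.5 |
| alpha | 10.0 | 98.2 | 0.7 |
| eta | 1.33 | 48.8 | 51.8 |
| eta | 4.00 | 57.3 | 42.8 |
| eta | 6.00 | 59.2 | 40.4 |
| eta | 10.0 | 60.4 | 39.8 |
| zeta | 2.50 | 100.4 | 0.3 |
| zeta | 5.00 | 99.9 | 0 |
| zeta | 8.00 | 99.1 | 0.4 |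
| zeta | 10.0 | 99.8 | 0.5 |

(readings scatter by 0.5 percentage points)

- the set-up with the highest amount of target at the outlet or at the end, in percent of the substrate put in ("none" if the first two lie within 2 percentage points) (maple / ash / oak / larch / none)
- amount of target at the outlet or at the end, in percent of the substrate put in, maple
- amount of target at the outlet or at the end, in percent of the substrate put in, ash
- amount of target at the outlet or at the end, in percent of the substrate put in, oak
- amount of target at the outlet or at the end, in percent of the substrate put in, larch

- the stated concentrations are those of everything mixed, before any reaction; amounts are the same in each set-up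
- the earlier runs were read with a standard deviation of 0.5 percentage points
- the feed brings no volume worth counting
- the earlier runs were made in a closed, stirred flask

The eta run stops with target at 60.4%, near the 61.9% its reagent allows in a one-to-one reaction, so [reagent] − [substrate] keeps its charged value. Ash and oak, once fed, therefore hold alpha's charge and stand on alpha's curve, entering it late.

Two times then count. The first is the wait after the feed, 2.00 h. The second is the tail lifetime, the pseudo-first-order time in which [substrate] falls by a factor e late in alpha, read between 2.00 h and 4.00 h as 2.57 h, longer than the early figure.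

Between 0.833 h and 2.00 h, alpha loses on average 0.115 h⁻¹ of the substrate charge, slower than the 0.150 h⁻¹ at which ash's feed brings reagent on that scale. The reckoning here therefore enters the tail at alpha's 9.8%. The ratio of wait to lifetime, 0.778, brings this to 4.50%, so ash and oak give about 95.5% target, while maple repeats alpha's 98.2%. A tank with this lifetime keeps roughly 20.4% substrate, so larch ranks last.

The forecast named maple, with 99%, ash 94.3%, oak 94.2% and larch 85.5%, 1.2 percentage points below this reckoning for ash, holding that “starved reagent or back-mixing only lowers the rate”.

The flasks give 98.7% for maple, 94.9% for ash, 94.7% for oak and 86.0% for larch, so the best is maple.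

    substrate + reagent → target, rate k1*[substrate]*[reagent]^1.5 (k = 0.590 M⁻¹·⁵ min⁻¹)
    target → over-reaction product (k = 1.50 × 10⁻⁵ min⁻¹)

In ash at 10.0 h, substrate has a half-life of 1.7 h, close to the 1.78 h from the tail lifetime and shorter than the wait, whereas target's half-life towards over-reaction product is 32 d, far longer than the run. The neighbour of ash charged with 0.084 M substrate lies off alpha's curve, holding 0.168 M reagent at the end against 0.0517 M in ash, and it ends with 0% substrate and 99.4% target.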